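The ratio that matters here compares the share of a charge that ends up as something other than E with a ceiling on that loss, and the earlier runs supply both.

| flask | L | remark | time |
|---|---|---|---|
| gamma | 0.024 M | run made earlier |  |
| delta | 0.037 M | run made earlier |  |
| flask | 0.017 M |  | 12 d |

| run | time / d | E / % | L / % |
|---|---|---|---|
| gamma | 0.104 | 67 | 8 |
| gamma | 0.250 | 82 | 4 |
| gamma | 0.625 | 73 | 0 |
| gamma | 1.67 | 45 | 2 |
| gamma | 4.00 | 25 | 4 |
| gamma | 10.0 | 23 | 0 |
| delta | 0.104 | 66 | 11 |
| delta | 0.250 | 85 | 2 |
| delta | 0.625 | 86 | 0 |
| delta | 1.67 | 64 | 1 |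
| delta | 4.00 | 46 | 3 |
| delta | 10.0 | 45 | 3 |

(scatter of a reading: 2 percentage points)

- a reading or a percentage of E counts all its forms, free or not
- a reading of L is of its free form alone

* the best time, 12 d at the latest, for E
* the amount of E, in percent of the L charged, at that time

At its last reading the gamma run has a share f = 77.0% of its charge no longer present as E. The delta run has lost a smaller share but more in concentration, C = 0.0204 M against 0.0185 M. My reading is that the loss is capped near C, with the gamma run still below the cap. For a charge c, the ceiling number N is the loss at the gamma share over that cap: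

N = f·c/C = 0.643

For this flask N is less than one, so it should keep the gamma share and end near 23.0% E. That lies far below the gamma run's highest reading, 82% at 0.250 d, so E should be taken early.

The forecast gives 78% at 0.27 d, and its end differs from mine: “E ends near zero by 12 d”.

The flask gives 80.0% at 0.251 d and still holds 25.6% E at 12 d, against the 23.0% reckoned from N.

    L → E (k = 3.70 × 10⁻⁴ s⁻¹)
    2 L ⇌ Q (K = 49.0 L mol⁻¹, k = 0.0210 L mol⁻¹ s⁻¹)
    L + E ⇌ J, settled at all times (K = 230 L mol⁻¹)
    E ⇌ Z (K = 2.90, k = 1.80 × 10⁻⁵ s⁻¹)
    D ⇌ E, rate k5*(cs5 - [E]) while solid is left; crystals form when [E] > cs5 (solubility = 7.70 mM, k = 0.00560 s⁻¹)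

In the flask, the early harvest is kinetic control and the plateau thermodynamic control. The passing of E into Z, both ways, takes the flask's peak from 100% down to 80.0%, and Z holds 74.4% at the end. In a neighbour flask with 0.068 M L, N = 2.57, above one, so the loss should stop at C and leave 70.0% E. Computed, that neighbour flask ends at 12 d with 67.2% E, all its forms counted, and 32.8% Z.

All runs stem from a simulated flask on assumed constants.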